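**Strategy.** Ring A (cyclohexenone: C1 ketone, C2 and C3 methoxy carbons, C4 carbinol, C5 side chain, C6 methyl) is disconnected at its tetrasubstituted C2=C3 enediol-ether bond. Both carbons are acyl-type, oxygen-bearing carbons flanked by the oxidised C1 and C4. C2 is therefore drawn from an ester carbonyl that keeps its own methoxyl, and C3 from a methoxy-substituted acyl ylide (polarity reversal). The key step, an intramolecular ester Wittig olefination of an acyclic keto-ylide ester (C1 as dimethyl ketal, C4 as ylide ketone), closes ring A with fixed enol-ether regiochemistry. Asymmetric conjugate methylation, enolate alkylation and a late Negishi coupling with the lactone (ring B) fragment, then reduction and ketal hydrolysis, complete the target.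

Key step: step 3

Remark on numbering: ring A positions are quoted with the numbering of the target throughout (C1 = ketone of the target, carried as a dimethyl ketal; C4 = carbinol of the target, a ketone until step 14). Systematic names of intermediates use their own numbering.

Assumption: in step 5 the (S,R,R)-phosphoramidite is written as the ligand that delivers the 5R adduct; if a test run shows the opposite sense, its mirror image is used.

**Step 1**
Reactants: 1 methyl 2,2-dimethoxyacetate; 2 benzyl prop-2-enoate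
Product: 4 5-benzyl 1-methyl 2,2-dimethoxypentanedioate, via lithium enolate 3 (not isolated)
Conditions: LiN(i-Pr)2 (1.05 equiv), THF, −78 °C; then 2 (slow addition), −78 °C; AcOH
Reagents that add atoms: none
Why: Michael addition of the α,α-dimethoxy ester enolate (a glyoxylate acyl-anion equivalent) to the acrylate at low temperature should give the glutarate skeleton with its two esters differentiated (methyl next to the ketal, benzyl remote); no stereocentre is formed.

**Step 2**
Reactants: 4 5-benzyl 1-methyl 2,2-dimethoxypentanedioate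
Product: 5 4,4,5-trimethoxy-5-oxopentanoic acid
Conditions: H2 (1 atm), Pd/C, EtOAc, rt
Reagents that add atoms: none
Why: Hydrogenolysis should cleave only the benzyl ester, since the methyl ester and the dimethyl ketal are inert to H2 over Pd/C.

**Step 3**
Reactants: 5 4,4,5-trimethoxy-5-oxopentanoic acid
Product: 8 2,3,4,4-tetramethoxycyclohex-2-en-1-one, via acid chloride 6 (not isolated), via acyl ylide 7 (not isolated)
Conditions: 1-chloro-N,N,2-trimethylprop-1-en-1-amine, CH2Cl2, 0 °C → rt; then Ph3P=CHOMe (2.1 equiv, from [Ph3PCH2OMe]Cl and NaN(SiMe3)2), THF, −78 → 0 °C; then PhMe (0.01 M), 110 °C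
Reagents that add atoms: (methoxymethyl)triphenylphosphonium chloride, used as its ylide, COC[P+](c1ccccc1)(c1ccccc1)c1ccccc1.[Cl-]
Why: Acid 5 is converted under neutral conditions into chloride 6, which C-acylates the methoxy ylide (the second equivalent acts as base) to give the carbonyl-stabilised α-methoxy ylide 7; on heating, the ylide carbon (future C3) adds to the only ester carbonyl (future C2) and the oxaphosphetane collapses to Ph3P=O and the C2=C3 double bond, the ester methoxyl staying on C2. The closest known reaction type is the intramolecular Wittig olefination of ester and thioester carbonyls by stabilised ylides, which closes cyclic enol ethers and vinylogous esters (4-alkoxybutenolides from α-hydroxy esters, bicyclic β-lactam enol and thioenol ethers from fully substituted ylide carbons). Ring A is closed by a 6-exo-trig attack of the ylide carbon on the ester carbonyl. No stereocentre is formed. The step needs olefination to win over Claisen-type acyl substitution and over intermolecular reaction: the ylide carbon carries no hydrogen, so loss of methoxide would give an acylphosphonium salt that cannot be stabilised by deprotonation and is reversible, whereas loss of Ph3P=O is irreversible, and high dilution favours ring closure. The regiochemistry of the vinylogous ester (ketone at C4, methoxyls on C2 and C3, ketal at C1) is fixed by construction, because each oxygen stays on the carbon that brought it.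

**Step 4**
Reactants: 8 2,3,4,4-tetramethoxycyclohex-2-en-1-one
Product: 10 2,3,4,4-tetramethoxycyclohexa-2,5-dien-1-one, via silyl dienol ether 9 (not isolated)
Conditions: LiN(i-Pr)2, Me3SiCl, THF, −78 °C; then Pd(OAc)2 (1.05 equiv), MeCN, rt
Reagents that add atoms: none
Why: Saegusa–Ito dehydrogenation: the only enolisable position is the CH2 next to the ketone, its silyl dienol ether should be oxidised by Pd(OAc)2 through β-hydride elimination, and the cross-conjugated dienone cannot tautomerise to a phenol because C1 is a ketal.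

**Step 5**
Reactants: 10 2,3,4,4-tetramethoxycyclohexa-2,5-dien-1-one
Product: 11 (5R)-2,3,4,4-tetramethoxy-5-methylcyclohex-2-en-1-one
Conditions: Me2Zn (2 equiv), Cu(OTf)2 (3 mol %), (S,R,R)-phosphoramidite [O,O′-(S)-1,1′-binaphthyl-2,2′-diyl N,N-bis((R)-1-phenylethyl)phosphoramidite] (6 mol %), PhMe, −30 °C; aq. NH4Cl
Reagents that add atoms: dimethylzinc, C[Zn]C
Why: Copper-catalysed enantioselective conjugate addition of a dialkylzinc to a 4,4-dialkoxycyclohexa-2,5-dienone: only the unsubstituted enone half is reactive (the other β-carbon carries a methoxy group), and the chiral phosphoramidite–copper catalyst should select the enone face that makes the new centre (C6 of the target) R.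

**Step 6**
Reactants: 12 but-3-yn-1-ol
Product: 15 (2E)-3-methylpent-2-ene-1,5-diol, via alkenylalane 13 (not isolated), via lithium alanate 14 (not isolated)
Conditions: Me3Al (3 equiv), Cp2ZrCl2 (0.25 equiv), CH2Cl2, 0 °C → rt; then n-BuLi, THF, −78 °C; then (CH2O)n, −78 °C → rt; aq. HCl
Reagents that add atoms: trimethylaluminium, C[Al](C)C; paraformaldehyde (as formaldehyde), C=O
Why: Zirconium-catalysed syn-carboalumination puts methyl on the internal and aluminium on the terminal alkyne carbon, which fixes the E-trisubstituted olefin, and the alanate should be hydroxymethylated by formaldehyde with retention of geometry.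

**Step 7**
Reactants: 15 (2E)-3-methylpent-2-ene-1,5-diol
Product: 16 (2E)-1,5-dibromo-3-methylpent-2-ene
Conditions: CBr4, PPh3, CH2Cl2, 0 °C
Reagents that add atoms: carbon tetrabromide, BrC(Br)(Br)Br
Why: Appel bromination should convert both primary alcohols under neutral conditions without disturbing the olefin geometry.

**Step 8**
Reactants: 11 (5R)-2,3,4,4-tetramethoxy-5-methylcyclohex-2-en-1-one; 16 (2E)-1,5-dibromo-3-methylpent-2-ene
Product: 18 (5R,6R)-6-[(2E)-5-bromo-3-methylpent-2-en-1-yl]-2,3,4,4-tetramethoxy-5-methylcyclohex-2-en-1-one, via lithium dienolate 17 (not isolated)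
Conditions: LiN(i-Pr)2, THF, −78 °C; then 16 (1.5 equiv), DMPU, −78 → −30 °C
Reagents that add atoms: none
Why: α′-Alkylation of a vinylogous ester enolate (deprotonation is possible only at C6 of 11): the allylic C–Br reacts far faster than the homoallylic one, and the electrophile should enter anti to the neighbouring methyl group, setting the trans-related 6R centre (C5 of the target).

**Step 9**
Reactants: 19 [(2S)-5-oxooxolan-2-yl]methyl 4-methylbenzenesulfonate
Product: 20 methyl 3-[(2S)-oxiran-2-yl]propanoate
Conditions: NaOMe (1.05 equiv), MeOH, 0 °C → rt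
Reagents that add atoms: sodium methoxide, [Na+].[O-]C
Why: Methanolysis of the lactone releases a γ-alkoxide that displaces the tosylate intramolecularly (epoxide formation); no bond to the stereocentre is broken, so its configuration is kept.

**Step 10**
Reactants: 20 methyl 3-[(2S)-oxiran-2-yl]propanoate
Product: 23 (5S)-5-(prop-2-yn-1-yl)oxolan-2-one, via silylalkynol ester 21 (not isolated), via alkynol ester 22 (not isolated)
Conditions: Me3SiC≡CLi (from Me3SiC≡CH, n-BuLi), BF3·OEt2, THF, −78 °C; then K2CO3, MeOH, rt; then TsOH (cat.), CH2Cl2, rt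
Reagents that add atoms: ethynyltrimethylsilane, C#C[Si](C)(C)C
Why: BF3-promoted opening of the terminal epoxide by the lithium acetylide at its CH2 terminus (the ester is tolerated at −78 °C), methanolytic C–Si cleavage and acid-catalysed lactonisation should give the propargyl lactone with the carbinol centre of 19 unchanged.

**Step 11**
Reactants: 23 (5S)-5-(prop-2-yn-1-yl)oxolan-2-one
Product: 25 (5S)-5-[(2E)-3-iodo-2-methylprop-2-en-1-yl]oxolan-2-one, via alkenylalane 24 (not isolated)
Conditions: Me3Al (3 equiv), Cp2ZrCl2 (0.2 equiv), H2O (1 equiv), CH2Cl2, −23 °C; then I2, THF, −23 → 0 °C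
Reagents that add atoms: trimethylaluminium, C[Al](C)C; iodine, II
Why: Water-accelerated zirconium-catalysed methylalumination at low temperature (where the lactone should only coordinate Me3Al) is syn and terminal-selective, and iodinolysis with retention gives the E-iodoalkene.

**Step 12**
Reactants: 25 (5S)-5-[(2E)-3-iodo-2-methylprop-2-en-1-yl]oxolan-2-one
Product: 27 (3R,5S)-5-[(2E)-3-iodo-2-methylprop-2-en-1-yl]-3-methyloxolan-2-one, via lithium enolate 26 (not isolated)
Conditions: LiN(i-Pr)2, THF, −78 °C; then MeI, −78 °C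
Reagents that add atoms: iodomethane, CI
Why: Enolate alkylation of a γ-substituted butyrolactone: methyl iodide should enter anti to the C5 substituent to give the 3,5-trans lactone (3R), and the iodoalkene, which has no β-hydrogen, tolerates the amide base at −78 °C.

**Step 13**
Reactants: 18 (5R,6R)-6-[(2E)-5-bromo-3-methylpent-2-en-1-yl]-2,3,4,4-tetramethoxy-5-methylcyclohex-2-en-1-one; 27 (3R,5S)-5-[(2E)-3-iodo-2-methylprop-2-en-1-yl]-3-methyloxolan-2-one
Product: 29 (5R,6R)-6-{(2E,6E)-3,7-dimethyl-8-[(2S,4R)-4-methyl-5-oxooxolan-2-yl]octa-2,6-dien-1-yl}-2,3,4,4-tetramethoxy-5-methylcyclohex-2-en-1-one, via alkylzinc bromide 28 (not isolated)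
Conditions: Zn dust, LiCl, THF, 50 °C; then 27, PdCl2(dppf) (5 mol %), THF/NMP, rt → 40 °C
Reagents that add atoms: none
Why: Negishi sp3–sp2 coupling: zinc inserts into the primary C–Br bond (ketone, ketal and enol ether are tolerated) and palladium should couple the alkylzinc with the alkenyl iodide with retention of the E geometry; no stereocentre is touched.

**Step 14**
Reactants: 29 (5R,6R)-6-{(2E,6E)-3,7-dimethyl-8-[(2S,4R)-4-methyl-5-oxooxolan-2-yl]octa-2,6-dien-1-yl}-2,3,4,4-tetramethoxy-5-methylcyclohex-2-en-1-one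
Product: 30 (1R,5R,6R)-6-{(2E,6E)-3,7-dimethyl-8-[(2S,4R)-4-methyl-5-oxooxolan-2-yl]octa-2,6-dien-1-yl}-2,3,4,4-tetramethoxy-5-methylcyclohex-2-en-1-ol
Conditions: LiBH(s-Bu)3 (1.2 equiv), THF, −78 °C; aq. NH4Cl
Reagents that add atoms: none
Why: 1,2-Reduction of the conjugated ketone by a bulky trialkylborohydride: equatorial attack should deliver the pseudoaxial alcohol cis to the adjacent side chain (C4 of the target, R), the fully substituted β-carbon rules out 1,4-reduction, and at −78 °C the lactone of ring B should not be attacked.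

**Step 15**
Reactants: 30 (1R,5R,6R)-6-{(2E,6E)-3,7-dimethyl-8-[(2S,4R)-4-methyl-5-oxooxolan-2-yl]octa-2,6-dien-1-yl}-2,3,4,4-tetramethoxy-5-methylcyclohex-2-en-1-ol
Product: 31 (4R,5R,6R)-4-hydroxy-2,3-dimethoxy-6-methyl-5-{(2E,6E)-3,7-dimethyl-8-[(2S,4R)-4-methyl-5-oxooxolan-2-yl]octa-2,6-dien-1-yl}cyclohex-2-en-1-one
Conditions: montmorillonite K10, wet CH2Cl2, rt
Reagents that add atoms: water, O
Why: Acid-catalysed hydrolysis of the dimethyl ketal, which ionises readily because its oxocarbenium ion is conjugated with the enol ether, should release the C1 ketone and complete the 2,3-dimethoxyenone without touching the stereocentres.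

**Compound list**

1 | methyl 2,2-dimethoxyacetate | COC(=O)C(OC)OC | starting material
2 | benzyl prop-2-enoate | C=CC(=O)OCc1ccccc1 | starting material
3 | lithium 1,2,2-trimethoxyethen-1-olate (lithium enolate of 1) | [Li]OC(OC)=C(OC)OC | intermediate
4 | 5-benzyl 1-methyl 2,2-dimethoxypentanedioate | COC(=O)C(OC)(OC)CCC(=O)OCc1ccccc1 | intermediate
5 | 4,4,5-trimethoxy-5-oxopentanoic acid | COC(=O)C(OC)(OC)CCC(=O)O | intermediate
6 | methyl 5-chloro-2,2-dimethoxy-5-oxopentanoate | COC(=O)C(OC)(OC)CCC(=O)Cl | intermediate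
7 | methyl 2,2,6-trimethoxy-5-oxo-6-(triphenyl-λ5-phosphanylidene)hexanoate | COC(=O)C(OC)(OC)CCC(=O)C(OC)=P(c1ccccc1)(c1ccccc1)c1ccccc1 | intermediate
8 | 2,3,4,4-tetramethoxycyclohex-2-en-1-one | COC1=C(OC)C(OC)(OC)CCC1=O | intermediate
9 | trimethyl[(4,4,5,6-tetramethoxycyclohexa-1,5-dien-1-yl)oxy]silane | COC1=C(OC)C(OC)(OC)CC=C1O[Si](C)(C)C | intermediate
10 | 2,3,4,4-tetramethoxycyclohexa-2,5-dien-1-one | COC1=C(OC)C(OC)(OC)C=CC1=O | intermediate
11 | (5R)-2,3,4,4-tetramethoxy-5-methylcyclohex-2-en-1-one | COC1=C(OC)C(OC)(OC)[C@H](C)CC1=O | intermediate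
12 | but-3-yn-1-ol | C#CCCO | starting material
13 | {(1E)-4-[(dimethylalumanyl)oxy]-2-methylbut-1-en-1-yl}dimethylalumane | C[Al](C)/C=C(\C)CCO[Al](C)C | intermediate
14 | lithium butyl{(1E)-4-[(dimethylalumanyl)oxy]-2-methylbut-1-en-1-yl}dimethylaluminate | [Li+].CCCC[Al-](C)(C)/C=C(\C)CCO[Al](C)C | intermediate
15 | (2E)-3-methylpent-2-ene-1,5-diol | OC/C=C(\C)CCO | intermediate
16 | (2E)-1,5-dibromo-3-methylpent-2-ene | BrC/C=C(\C)CCBr | intermediate
17 | lithium (3R)-4,4,5,6-tetramethoxy-3-methylcyclohexa-1,5-dien-1-olate | COC1=C(OC)C(OC)(OC)[C@H](C)C=C1O[Li] | intermediate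
18 | (5R,6R)-6-[(2E)-5-bromo-3-methylpent-2-en-1-yl]-2,3,4,4-tetramethoxy-5-methylcyclohex-2-en-1-one | COC1=C(OC)C(OC)(OC)[C@H](C)[C@@H](C/C=C(\C)CCBr)C1=O | intermediate
19 | [(2S)-5-oxooxolan-2-yl]methyl 4-methylbenzenesulfonate | Cc1ccc(cc1)S(=O)(=O)OC[C@@H]1CCC(=O)O1 | starting material
20 | methyl 3-[(2S)-oxiran-2-yl]propanoate | COC(=O)CC[C@H]1CO1 | intermediate
21 | methyl (4S)-4-hydroxy-7-(trimethylsilyl)hept-6-ynoate | COC(=O)CC[C@H](O)CC#C[Si](C)(C)C | intermediate
22 | methyl (4S)-4-hydroxyhept-6-ynoate | COC(=O)CC[C@H](O)CC#C | intermediate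
23 | (5S)-5-(prop-2-yn-1-yl)oxolan-2-one | C#CC[C@@H]1CCC(=O)O1 | intermediate
24 | dimethyl{(1E)-2-methyl-3-[(2S)-5-oxooxolan-2-yl]prop-1-en-1-yl}alumane | C[Al](C)/C=C(\C)C[C@@H]1CCC(=O)O1 | intermediate
25 | (5S)-5-[(2E)-3-iodo-2-methylprop-2-en-1-yl]oxolan-2-one | I/C=C(\C)C[C@@H]1CCC(=O)O1 | intermediate
26 | lithium (5S)-5-[(2E)-3-iodo-2-methylprop-2-en-1-yl]-4,5-dihydrofuran-2-olate | I/C=C(\C)C[C@@H]1CC=C(O[Li])O1 | intermediate
27 | (3R,5S)-5-[(2E)-3-iodo-2-methylprop-2-en-1-yl]-3-methyloxolan-2-one | I/C=C(\C)C[C@@H]1C[C@@H](C)C(=O)O1 | intermediate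
28 | bromo{(3E)-3-methyl-5-[(1R,6R)-3,4,5,5-tetramethoxy-6-methyl-2-oxocyclohex-3-en-1-yl]pent-3-en-1-yl}zinc | COC1=C(OC)C(OC)(OC)[C@H](C)[C@@H](C/C=C(\C)CC[Zn]Br)C1=O | intermediate
29 | (5R,6R)-6-{(2E,6E)-3,7-dimethyl-8-[(2S,4R)-4-methyl-5-oxooxolan-2-yl]octa-2,6-dien-1-yl}-2,3,4,4-tetramethoxy-5-methylcyclohex-2-en-1-one | COC1=C(OC)C(OC)(OC)[C@H](C)[C@@H](C/C=C(\C)CC/C=C(\C)C[C@@H]2C[C@@H](C)C(=O)O2)C1=O | intermediate
30 | (1R,5R,6R)-6-{(2E,6E)-3,7-dimethyl-8-[(2S,4R)-4-methyl-5-oxooxolan-2-yl]octa-2,6-dien-1-yl}-2,3,4,4-tetramethoxy-5-methylcyclohex-2-en-1-ol | COC1=C(OC)C(OC)(OC)[C@H](C)[C@@H](C/C=C(\C)CC/C=C(\C)C[C@@H]2C[C@@H](C)C(=O)O2)[C@H]1O | intermediate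
31 | (4R,5R,6R)-4-hydroxy-2,3-dimethoxy-6-methyl-5-{(2E,6E)-3,7-dimethyl-8-[(2S,4R)-4-methyl-5-oxooxolan-2-yl]octa-2,6-dien-1-yl}cyclohex-2-en-1-one | COC1=C(OC)[C@H](O)[C@H](C/C=C(\C)CC/C=C(\C)C[C@@H]2C[C@@H](C)C(=O)O2)[C@@H](C)C1=O | target

**Totals.** Total step count: 15. Longest linear sequence: 9 steps (steps 1, 2, 3, 4, 5, 8, 13, 14, 15).

**Steps most likely to fail**

Step 3 (ring closure). The fully substituted ylide carbon may fail to add to the hindered α,α-dimethoxy ester, or the tetrahedral adduct may revert instead of collapsing to the oxaphosphetane, so that the sequence stalls at 7 or drifts into intermolecular acyl transfer. The fallback forms the same C2–C3 bond by enolate chemistry and sets out from acid 5 through its chloride 6. Diazomethane converts 6 into the diazoketone methyl 6-diazo-2,2-dimethoxy-5-oxohexanoate F1. Rh2(OAc)4-catalysed O–H insertion in methanol gives the methoxymethyl ketone methyl 2,2,6-trimethoxy-5-oxohexanoate F2. KOt-Bu in THF then brings about the intramolecular Claisen (Dieckmann) condensation of the methoxymethyl ketone enolate onto the ester to give 2,4,4-trimethoxycyclohexane-1,3-dione F3. Acid-catalysed enol etherification (HC(OMe)3, MeOH, camphorsulfonic acid) at the more electrophilic carbonyl next to the ketal should give 8, where the route is rejoined. The regiochemistry of this etherification is not secured by construction; a regioisomeric enol ether would have to be separated or re-equilibrated in acidic methanol.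

Step 5 (asymmetric conjugate methylation). Methyl transfer from zinc to the hindered β-carbon next to the ketal may be slow, and the discrimination of the two enone faces may be insufficient. The fallback replaces asymmetric catalysis by resolution and sets out from 10. Me2CuLi (Et2O, −78 °C) adds to the same β-carbon without facial bias to give racemic 2,3,4,4-tetramethoxy-5-methylcyclohex-2-en-1-one F4. Preparative chromatography on a chiral stationary phase separates it into the unwanted (5S)-2,3,4,4-tetramethoxy-5-methylcyclohex-2-en-1-one F5 and the (5R)-enantiomer 11, where the route is rejoined.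

Step 14 (ketone reduction). The hydride may attack the lactone of ring B if the deactivated vinylogous ester ketone reacts sluggishly, or it may be delivered from the wrong face. The fallback changes the order of events so that the ketone is reduced before any lactone is present, and sets out from bromide 18. Reduction with LiBH(s-Bu)3 (THF, −78 °C) gives (1R,5R,6R)-6-[(2E)-5-bromo-3-methylpent-2-en-1-yl]-2,3,4,4-tetramethoxy-5-methylcyclohex-2-en-1-ol F6; at this stage a more reactive hydride, or a Mitsunobu inversion of an epimeric alcohol, can be used freely. Et3SiCl and imidazole give its triethylsilyl ether F7. Zinc insertion gives the alkylzinc bromide F8, which is coupled with 27 as in step 13 to give the silyl-protected coupling product F9. A single treatment with dilute aqueous acid then cleaves the silyl ether and the ketal together and returns the route at the target 31.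

**Further compounds**

F1 | step 3 | methyl 6-diazo-2,2-dimethoxy-5-oxohexanoate | COC(=O)C(OC)(OC)CCC(=O)C=[N+]=[N-]
F2 | step 3 | methyl 2,2,6-trimethoxy-5-oxohexanoate | COCC(=O)CCC(OC)(OC)C(=O)OC
F3 | step 3 | 2,4,4-trimethoxycyclohexane-1,3-dione | COC1C(=O)CCC(OC)(OC)C1=O
F4 | step 5 | rac-2,3,4,4-tetramethoxy-5-methylcyclohex-2-en-1-one | COC1=C(OC)C(OC)(OC)C(C)CC1=O
F5 | step 5 | (5S)-2,3,4,4-tetramethoxy-5-methylcyclohex-2-en-1-one | COC1=C(OC)C(OC)(OC)[C@@H](C)CC1=O
F6 | step 14 | (1R,5R,6R)-6-[(2E)-5-bromo-3-methylpent-2-en-1-yl]-2,3,4,4-tetramethoxy-5-methylcyclohex-2-en-1-ol | COC1=C(OC)C(OC)(OC)[C@H](C)[C@@H](C/C=C(\C)CCBr)[C@H]1O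
F7 | step 14 | {[(1R,5R,6R)-6-[(2E)-5-bromo-3-methylpent-2-en-1-yl]-2,3,4,4-tetramethoxy-5-methylcyclohex-2-en-1-yl]oxy}triethylsilane | COC1=C(OC)C(OC)(OC)[C@H](C)[C@@H](C/C=C(\C)CCBr)[C@H]1O[Si](CC)(CC)CC
F8 | step 14 | bromo{(3E)-3-methyl-5-[(1R,2R,6R)-3,4,5,5-tetramethoxy-6-methyl-2-(triethylsilyloxy)cyclohex-3-en-1-yl]pent-3-en-1-yl}zinc | COC1=C(OC)C(OC)(OC)[C@H](C)[C@@H](C/C=C(\C)CC[Zn]Br)[C@H]1O[Si](CC)(CC)CC
F9 | step 14 | (3R,5S)-3-methyl-5-{(2E,6E)-2,6-dimethyl-8-[(1R,2R,6R)-3,4,5,5-tetramethoxy-6-methyl-2-(triethylsilyloxy)cyclohex-3-en-1-yl]octa-2,6-dien-1-yl}oxolan-2-one | COC1=C(OC)C(OC)(OC)[C@H](C)[C@@H](C/C=C(\C)CC/C=C(\C)C[C@@H]2C[C@@H](C)C(=O)O2)[C@H]1O[Si](CC)(CC)CC
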